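The runs come from a simulation from invented constants, and the scatter is random.

Across your three runs the constants are L at 2 mM and 4 portions of E, 3.0 s apart, so E and D are the charges that differ, and I look there.

| flask | L | E | D | remark | time |
|---|---|---|---|---|---|
| south | 2 mM | 1.3 equiv (in portions, 4) | 0.13 mM | run made earlier; portions every 3.0 s |  |
| east | 2 mM | 1.3 equiv (in portions, 4) | 0.30 mM | run made earlier; portions every 3.0 s |  |
| north | 2 mM | 2.6 equiv (in portions, 4) | 0.20 mM | run made earlier; portions every 3.0 s |  |
| flask | 2.0 mM | 1.30 equiv (in portions, 4) | 0.200 mM | the portions of E follow each other after 3.0 s, the first at the start | 5.0 min |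

- south (time / min: L / %, J / %): 0.500: 86.9, 10.7; 1.00: 82.2, 15.6; 2.50: 81.6, 16.5; 6.00: 81.5, 17.1
- east (time / min: L / %, J / %): 1.50: 82.9, 15.8; 3.00: 81.8, 15.0; 5.00: 83.2, 15.1; 6.00: 82.9, 15.7
- north (time / min: L / %, J / %): 0.833: 69.5, 29.2; 2.00: 65.9, 32.2; 4.00: 66.5, 32.5; 6.00: 64.8, 31.5

(standard deviation of a reading: 0.5 percentage points)

- the numbers in the tables scatter by 0.5 percentage points (one standard deviation)
- at the start none of L is in solution
- what has only dissolved of L counts as not reacted
- a reading or a percentage of J counts all its forms, free or not
- the reaction counts as stopped when no species that holds the L changes by six tenths of a point or more over the second half of the time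

1. the state of affairs at 5.0 min: stopped, and by what, or still going (for what has run out or reacted, a solid counts together with what of it has only dissolved) (it is still moving / all of L has reacted / E has run out first)
2. part of the L that has turned into other species by 5.0 min (what has only dissolved does not count)
3. how much J there is at 5.0 min, in percent of the L charged

J lies flat within the scatter at the last two readings of each run, so I average those: south 16.8 %, east 15.4 %, north 32.0 %. North has twice the E of south, with D also different, and twice the J, so I read E as the limiting reagent, though charged above one equivalent. From south to east, the J lost reads 16.5 % of the D added, a rough reading. I take it that D removes E one for one, and that each mM of E removed costs a fixed share of J.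

So I subtract D from the E charge and divide the J made by the rest: south 13.6 %, east 13.4 %, north 12.8 %, mean 13.3 %. I call this the E yield: J formed per mM of E that D leaves.

In your flask D leaves 2.40 mM of E, so I expect J at 15.9 %. L and J together fall short of the charge by about 1.8 percentage points. I read that as dissolved L, which does not count as reacted, so my conversion equals my J. Your forecast says “E is the limiting factor”, with the ending "E has run out first", J 16.2 % and conversion 18 %. I share its ending and differ on conversion, so watch the plateau of J, not the fall of L.

The flask gives the ending "E has run out first", with J 16.1 % and conversion 16.1 %, so the forecast held on the ending, and on J and conversion within the tolerance.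

    L ⇌ X, rate k1*(cs1 - [X]) while solid is left; crystals form when [X] > cs1 (solubility = 0.0450 mM, k = 3.66 /s)
    X + E → J (k = 155 /M/s)
    E + D → Z (k = 10300 /M/s)
    G ⇌ J, rate k4*(cs4 - [J]) while solid is left; crystals form when [J] > cs4 (solubility = 0.880 mM, k = 1.34 /s)
    E → Q (k = 0.0432 /s)

At 5.00 min the flask has E at 0 % of its charge, and its E yield reads 13.4 %. The flask also holds X at 2.25 %, dissolved and not reacted, while the forecast's conversion stands 1.9 points above the flask's. The neighbouring flask with 0.780 equiv of E has 1.36 mM of E charged beyond its D, so the E yield gives J at 9.02 %. That neighbouring flask ends with J at 9.24 %.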